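The 1,2-dioxane (O1, O2, C3–C6) is cut at C4–C5 and O2–C3. Because C3–O2 lies β to the carboxyl carbon of the propanoic acid arm, C3, C2 of the acid and CO2H are read as a β-lactone, and the tertiary peroxide at C6 as a perhydrolysed epoxide. In one flask the primary radical at C5 of a β-(silylperoxy)alkyl bromide adds to the exocyclic CH2 (C4) of an enantiopure 3-methyl-4-methylidene-β-lactone. The lactone methyl group steers hydrogen transfer to C3, and two SN2 inversions (bromide, then the peroxide oxygen) replace the lactone C–O bond by O2–C3, closing the ring and releasing the acid.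

Key step: step 8

Assumption: the antipode named for the binaphthoxide catalyst (step 1) is taken to be the one that delivers (S)-2; if the sense proves opposite, the other antipode is used. For the resolving amine (step 5), the antipode that delivers (R)-8 is meant.
Remark: the CIP label of the quaternary peroxide carbon alternates between R and S along the route only because the ranking of its two CH2 arms changes; no bond to this carbon is made or broken after step 2.

Step 1
Reactants: 1 methyl 4-oxopentanoate (methyl levulinate)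
Product: 2 methyl 3-[(2S)-2-methyloxiran-2-yl]propanoate
Conditions: Me3S(O)I, NaH, LaLi3[(S)-binaphthoxide]3 (5 mol %), (2,4,6-(MeO)3C6H2)3P=O (5 mol %), 5 Å MS, THF, rt
Reagents that add atoms: trimethylsulfoxonium iodide, C[S+](C)(C)=O.[I-]
Why: Catalytic asymmetric Corey–Chaykovsky epoxidation of a methyl ketone; the chiral lanthanum/lithium binaphthoxide complex binds ketone and ylide and differentiates the ketone faces, which sets the future C6 as (S), while the ester is much less electrophilic toward the stabilised ylide.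

Step 2
Reactants: 2 methyl 3-[(2S)-2-methyloxiran-2-yl]propanoate
Product: 3 methyl (4R)-4-hydroperoxy-5-hydroxy-4-methylpentanoate
Conditions: H2O2 (anhydrous, in Et2O), H3PMo12O40 (cat.), Et2O, rt
Reagents that add atoms: hydrogen peroxide, OO
Why: Phosphomolybdic acid-catalysed perhydrolysis of a 2,2-disubstituted epoxide; hydrogen peroxide should attack the tertiary carbon with SN2-like inversion, giving the (R)-tertiary hydroperoxide and leaving the epoxide oxygen as the primary alcohol on the future C5.

Step 3
Reactants: 3 methyl (4R)-4-hydroperoxy-5-hydroxy-4-methylpentanoate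
Product: 4 methyl (4R)-5-hydroxy-4-methyl-4-[(triethylsilyl)peroxy]pentanoate
Conditions: Et3SiCl (1.0 equiv), Et3N, CH2Cl2, −78 to −40 °C
Reagents that add atoms: chlorotriethylsilane, CC[Si](Cl)(CC)CC
Why: Chemoselective silylation; the more acidic and α-effect-activated hydroperoxide should be silylated ahead of the primary alcohol with one equivalent of chlorosilane at low temperature, masking O–O–H for the radical step.

Step 4
Reactants: 4 methyl (4R)-5-hydroxy-4-methyl-4-[(triethylsilyl)peroxy]pentanoate
Product: 6 methyl (4R)-5-bromo-4-methyl-4-[(triethylsilyl)peroxy]pentanoate, via triflate 5 (not isolated)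
Conditions: Tf2O, 2,6-lutidine, CH2Cl2, −78 °C; then Bu4NBr, −78 to 0 °C
Reagents that add atoms: tetrabutylammonium bromide, CCCC[N+](CCCC)(CCCC)CCCC.[Br-]
Why: Triflation followed by SN2 halide exchange; only a triflate is reactive enough for displacement at this neopentyl-type carbon, and the non-reducing bromide spares the silyl peroxide, C6 being untouched.

Step 5
Reactants: 7 rac-2-methylbut-3-enoic acid
Product: 8 (2R)-2-methylbut-3-enoic acid
Conditions: 1-phenylethylamine of the appropriate handedness, EtOAc, fractional crystallisation; then aq. HCl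
Reagents that add atoms: none
Why: Classical resolution through diastereomeric ammonium salts should give the (R)-acid whose stereocentre becomes C2 of the propanoic acid arm.

Step 6
Reactants: 8 (2R)-2-methylbut-3-enoic acid
Product: 9 (3R,4S)-4-(iodomethyl)-3-methyloxetan-2-one (trans isomer expected as the major one; the C4 epimer is equally usable)
Conditions: I2, aq. NaHCO3, Et2O, 0 °C, dark
Reagents that add atoms: iodine, II
Why: Kinetic iodolactonisation of a β,γ-unsaturated acid (4-exo attack of carboxylate on the iodonium ion) gives the β-lactone; the C4 configuration is erased in step 7 and C3 is not touched.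

Step 7
Reactants: 9 (3R,4S)-4-(iodomethyl)-3-methyloxetan-2-one
Product: 10 (3R)-3-methyl-4-methylideneoxetan-2-one
Conditions: AgF, 2,6-lutidine, MeCN, rt, dark
Reagents that add atoms: none
Why: Silver fluoride-assisted E2 dehydroiodination of a β-oxygenated primary iodide, the standard route to exocyclic enol ethers, should give the enol lactone; the only β-hydrogen is on C4 and the hindered weak base does not enolise C3.

Step 8
Reactants: 6 methyl (4R)-5-bromo-4-methyl-4-[(triethylsilyl)peroxy]pentanoate; 10 (3R)-3-methyl-4-methylideneoxetan-2-one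
Product: 13 (2R)-2-[(3S,6S)-6-(3-methoxy-3-oxopropyl)-6-methyl-1,2-dioxan-3-yl]propanoic acid, via cis-β-lactone 11 (not isolated), via β-bromo acid 12 (not isolated)
Conditions: 10 (5 equiv, excess recovered), (Me3Si)3SiH (slow addition), Et3B (cat.), air, PhMe, 0 °C; evaporation; MgBr2·OEt2, Et2O, 0 °C; then Bu4NF, THF, 0 °C; aq. HCl
Reagents that add atoms: none
Why: Proposed new method: the tris(trimethylsilyl)silyl radical abstracts bromine from 6, the primary β-(silylperoxy)alkyl radical adds to the terminal carbon of the strained enol-lactone alkene of 10 (C4–C5 bond), and the oxetanyl radical takes hydrogen from the silane on the face anti to the ring methyl group to give cis-lactone 11; bromide then opens 11 at the alkyl C–O carbon with inversion (12), and the fluoride-released peroxide anion displaces bromide by 6-exo-tet SN2 with a second inversion (O2–C3 bond), setting the acid free. The closest known reaction types are Giese-type reductive additions of alkyl halides to enol esters, SN2 alkyl–oxygen opening of β-lactones by halide and intramolecular alkylation of peroxide anions; their union on a peroxide-bearing radical is new. The new stereocentre C3 is controlled by the lactone methyl group (cis-selective hydrogen transfer) and by the two stereospecific displacements, which together give net retention and hence 3S; C2 of the acid and C6 are carried in unchanged. The step needs radical addition to outrun γ-scission of the β-peroxyalkyl radical to an epoxide (excess 10, slow silane addition, poor leaving ability of a silyloxyl radical) and needs peroxide attack at carbon rather than elimination (six-membered transition state, carboxylate form of 12).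

Step 9
Reactants: 13 (2R)-2-[(3S,6S)-6-(3-methoxy-3-oxopropyl)-6-methyl-1,2-dioxan-3-yl]propanoic acid
Product: 14 (2R)-2-[(3S,6S)-6-methyl-6-(3-oxopropyl)-1,2-dioxan-3-yl]propanoic acid
Conditions: i-Bu2AlH (2.2 equiv), CH2Cl2, −78 °C; aq. Rochelle salt
Reagents that add atoms: none
Why: Low-temperature DIBAL-H half-reduction of the methyl ester through the stable aluminium hemiacetal; the acid is held as an unreactive aluminium carboxylate and the hindered dialkyl peroxide should be inert at −78 °C.

Step 10
Reactants: 15 4-(2,6,6-trimethylcyclohex-1-en-1-yl)butan-2-one (dihydro-β-ionone); 16 2,4,6-tri(propan-2-yl)benzenesulfonohydrazide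
Product: 17 N'-[(2E)-4-(2,6,6-trimethylcyclohex-1-en-1-yl)butan-2-ylidene]-2,4,6-tri(propan-2-yl)benzenesulfonohydrazide
Conditions: MeOH, cat. HCl, rt
Reagents that add atoms: none
Why: Condensation of a methyl ketone with an arenesulfonyl hydrazide gives the hydrazone needed for the Shapiro reaction.

Step 11
Reactants: 17 N'-[(2E)-4-(2,6,6-trimethylcyclohex-1-en-1-yl)butan-2-ylidene]-2,4,6-tri(propan-2-yl)benzenesulfonohydrazide; 14 (2R)-2-[(3S,6S)-6-methyl-6-(3-oxopropyl)-1,2-dioxan-3-yl]propanoic acid
Product: 19 (2R)-2-[(3S,6R)-6-[(3RS)-3-hydroxy-4-methylidene-6-(2,6,6-trimethylcyclohex-1-en-1-yl)hexyl]-6-methyl-1,2-dioxan-3-yl]propanoic acid, via vinyllithium 18 (not isolated)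
Conditions: 17 (2.5 equiv), n-BuLi (2 equiv per 17), THF, −78 to 0 °C; then 14, −78 °C; aq. NH4Cl
Reagents that add atoms: none
Why: Shapiro reaction (deprotonation at N–H and at the less hindered α-methyl group, loss of N2 and sulfinate) gives the 2-lithio-1-alkene, which should add to the aldehyde at −78 °C faster than it attacks the hindered peroxide; one equivalent is spent on the acid, and the carbinol centre is formed without control and corrected in steps 12 and 13.

Step 12
Reactants: 19 (2R)-2-[(3S,6R)-6-[(3RS)-3-hydroxy-4-methylidene-6-(2,6,6-trimethylcyclohex-1-en-1-yl)hexyl]-6-methyl-1,2-dioxan-3-yl]propanoic acid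
Product: 20 (2R)-2-[(3S,6S)-6-methyl-6-[4-methylidene-3-oxo-6-(2,6,6-trimethylcyclohex-1-en-1-yl)hexyl]-1,2-dioxan-3-yl]propanoic acid
Conditions: Dess–Martin periodinane, CH2Cl2, 0 °C to rt
Reagents that add atoms: none
Why: Dess–Martin oxidation of the allylic alcohol to the α-methylidene ketone is neutral and should leave peroxide, acid and alkenes untouched.

Step 13
Reactants: 20 (2R)-2-[(3S,6S)-6-methyl-6-[4-methylidene-3-oxo-6-(2,6,6-trimethylcyclohex-1-en-1-yl)hexyl]-1,2-dioxan-3-yl]propanoic acid
Product: 21 (2R)-2-[(3S,6R)-6-[(3R)-3-hydroxy-4-methylidene-6-(2,6,6-trimethylcyclohex-1-en-1-yl)hexyl]-6-methyl-1,2-dioxan-3-yl]propanoic acid (CNP0205216.4)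
Conditions: (S)-2-methyl-CBS-oxazaborolidine (0.3 equiv), catecholborane, PhMe, −78 °C; MeOH, aq. work-up
Reagents that add atoms: none
Why: Corey–Bakshi–Shibata reduction; the (S)-oxazaborolidine binds the ketone with the 1-substituted vinyl group as the large substituent and directs hydride to the face that gives the (R)-allylic alcohol, and catecholborane should not reduce the acid or the dialkyl peroxide at −78 °C.

Compound list
1 | methyl 4-oxopentanoate | CC(=O)CCC(=O)OC | starting material
2 | methyl 3-[(2S)-2-methyloxiran-2-yl]propanoate | C[C@]1(CCC(=O)OC)CO1 | intermediate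
3 | methyl (4R)-4-hydroperoxy-5-hydroxy-4-methylpentanoate | COC(=O)CC[C@](C)(CO)OO | intermediate
4 | methyl (4R)-5-hydroxy-4-methyl-4-[(triethylsilyl)peroxy]pentanoate | COC(=O)CC[C@](C)(CO)OO[Si](CC)(CC)CC | intermediate
5 | methyl (4R)-4-methyl-4-[(triethylsilyl)peroxy]-5-[(trifluoromethanesulfonyl)oxy]pentanoate | COC(=O)CC[C@](C)(COS(=O)(=O)C(F)(F)F)OO[Si](CC)(CC)CC | intermediate
6 | methyl (4R)-5-bromo-4-methyl-4-[(triethylsilyl)peroxy]pentanoate | COC(=O)CC[C@](C)(CBr)OO[Si](CC)(CC)CC | intermediate
7 | rac-2-methylbut-3-enoic acid | C=CC(C)C(=O)O | starting material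
8 | (2R)-2-methylbut-3-enoic acid | C=C[C@@H](C)C(=O)O | intermediate
9 | (3R,4S)-4-(iodomethyl)-3-methyloxetan-2-one | C[C@@H]1[C@@H](CI)OC1=O | intermediate
10 | (3R)-3-methyl-4-methylideneoxetan-2-one | C[C@@H]1C(=C)OC1=O | intermediate
11 | methyl (4S)-4-methyl-6-[(2S,3R)-3-methyl-4-oxooxetan-2-yl]-4-[(triethylsilyl)peroxy]hexanoate | C[C@@H]1[C@H](CC[C@@](C)(CCC(=O)OC)OO[Si](CC)(CC)CC)OC1=O | intermediate
12 | (2S,3R,6R)-3-bromo-9-methoxy-2,6-dimethyl-9-oxo-6-[(triethylsilyl)peroxy]nonanoic acid | OC(=O)[C@H](C)[C@H](Br)CC[C@@](C)(CCC(=O)OC)OO[Si](CC)(CC)CC | intermediate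
13 | (2R)-2-[(3S,6S)-6-(3-methoxy-3-oxopropyl)-6-methyl-1,2-dioxan-3-yl]propanoic acid | COC(=O)CC[C@]1(C)CC[C@@H]([C@@H](C)C(=O)O)OO1 | intermediate
14 | (2R)-2-[(3S,6S)-6-methyl-6-(3-oxopropyl)-1,2-dioxan-3-yl]propanoic acid | O=CCC[C@]1(C)CC[C@@H]([C@@H](C)C(=O)O)OO1 | intermediate
15 | 4-(2,6,6-trimethylcyclohex-1-en-1-yl)butan-2-one | CC(=O)CCC1=C(C)CCCC1(C)C | starting material
16 | 2,4,6-tri(propan-2-yl)benzenesulfonohydrazide | CC(C)c1cc(C(C)C)c(S(=O)(=O)NN)c(C(C)C)c1 | starting material
17 | N'-[(2E)-4-(2,6,6-trimethylcyclohex-1-en-1-yl)butan-2-ylidene]-2,4,6-tri(propan-2-yl)benzenesulfonohydrazide | C/C(CCC1=C(C)CCCC1(C)C)=N\NS(=O)(=O)c1c(C(C)C)cc(C(C)C)cc1C(C)C | intermediate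
18 | [4-(2,6,6-trimethylcyclohex-1-en-1-yl)but-1-en-2-yl]lithium | [Li]C(=C)CCC1=C(C)CCCC1(C)C | intermediate
19 | (2R)-2-[(3S,6R)-6-[(3RS)-3-hydroxy-4-methylidene-6-(2,6,6-trimethylcyclohex-1-en-1-yl)hexyl]-6-methyl-1,2-dioxan-3-yl]propanoic acid | C=C(CCC1=C(C)CCCC1(C)C)C(O)CC[C@]1(C)CC[C@@H]([C@@H](C)C(=O)O)OO1 | intermediate
20 | (2R)-2-[(3S,6S)-6-methyl-6-[4-methylidene-3-oxo-6-(2,6,6-trimethylcyclohex-1-en-1-yl)hexyl]-1,2-dioxan-3-yl]propanoic acid | C=C(CCC1=C(C)CCCC1(C)C)C(=O)CC[C@]1(C)CC[C@@H]([C@@H](C)C(=O)O)OO1 | intermediate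
21 | (2R)-2-[(3S,6R)-6-[(3R)-3-hydroxy-4-methylidene-6-(2,6,6-trimethylcyclohex-1-en-1-yl)hexyl]-6-methyl-1,2-dioxan-3-yl]propanoic acid | C=C(CCC1=C(C)CCCC1(C)C)[C@H](O)CC[C@]1(C)CC[C@@H]([C@@H](C)C(=O)O)OO1 | target

Total step count: 13. Longest linear sequence: 9 steps (1, 2, 3, 4, 8, 9, 11, 12, 13).

Steps most likely to fail

1. Step 8 (Proposed new method).
- What may go wrong: addition of the weakly nucleophilic primary radical to the enol-lactone alkene may be too slow, so that γ-scission to the epoxide, premature hydrogen transfer or telomerisation takes over. Hydrogen transfer to the oxetanyl radical may also be poorly face-selective.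
- Fallback (known chemistry, from 6 back to 13): bromide 6 is added under the same Giese-type conditions to the polarity-matched vinyl sulfone 2-(trimethylsilyl)ethyl 2-methyl-3-(phenylsulfonyl)but-3-enoate. This should give 2-(trimethylsilyl)ethyl (6R)-9-methoxy-2,6-dimethyl-9-oxo-3-(phenylsulfonyl)-6-[(triethylsilyl)peroxy]nonanoate F1.
- DBU then expels benzenesulfinate (E1cB) to give 2-(trimethylsilyl)ethyl (2E,6S)-9-methoxy-2,6-dimethyl-9-oxo-6-[(triethylsilyl)peroxy]non-2-enoate F2.
- Fluoride frees the peroxide anion, which closes the ring by 6-exo peroxy-Michael addition to 2-(trimethylsilyl)ethyl (2R)-2-[(3S,6S)-6-(3-methoxy-3-oxopropyl)-6-methyl-1,2-dioxan-3-yl]propanoate F3. The same fluoride cleaves its ester to 13.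
- Cost of this fallback: C3 and C2 of the acid are then set only by the chair transition state and by enolate protonation, so diastereomers of 13 would have to be separated.

2. Step 4.
- What may go wrong: displacement at the neopentyl carbon may be slow enough for the neighbouring peroxide oxygen to close a four-membered ring, or for a 1,2-alkyl shift to a peroxycarbenium ion to intervene.
- Fallback (from 4 back to 13): alcohol 4 is condensed with 3-phenyl-1,3-benzoxazol-3-ium tetrafluoroborate and pyridine to methyl (4R)-4-methyl-5-[(3-phenyl-2,3-dihydro-1,3-benzoxazol-2-yl)oxy]-4-[(triethylsilyl)peroxy]pentanoate F4.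
- Visible-light photoredox catalysis (Ir(ppy)2(dtbbpy)PF6, blue light) then generates the same C5 radical by C–O scission, with no substitution at the neopentyl carbon. It is trapped by the vinyl sulfone of the first fallback to give F1, which rejoins the route at 13 through F2 and F3.

3. Step 3.
- What may go wrong: chemoselectivity may be lost, with silylation of the primary alcohol or of both oxygen functions.
- Fallback (from 3 back to 4): both functions are silylated (Et3SiOTf, 2,6-lutidine) to methyl (4R)-4-methyl-5-[(triethylsilyl)oxy]-4-[(triethylsilyl)peroxy]pentanoate F5.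
- The primary silyl ether is then cleaved selectively by mild acid methanolysis (pyridinium p-toluenesulfonate, MeOH, 0 °C), since the less basic peroxide oxygen should be protonated more slowly. This returns 4.

Further compounds
F1 | step 8 | 2-(trimethylsilyl)ethyl (6R)-9-methoxy-2,6-dimethyl-9-oxo-3-(phenylsulfonyl)-6-[(triethylsilyl)peroxy]nonanoate (mixture at C2 and C3) | C[Si](C)(C)CCOC(=O)C(C)C(CC[C@@](C)(CCC(=O)OC)OO[Si](CC)(CC)CC)S(=O)(=O)c1ccccc1
F2 | step 8 | 2-(trimethylsilyl)ethyl (2E,6S)-9-methoxy-2,6-dimethyl-9-oxo-6-[(triethylsilyl)peroxy]non-2-enoate | C[Si](C)(C)CCOC(=O)/C(C)=C/CC[C@@](C)(CCC(=O)OC)OO[Si](CC)(CC)CC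
F3 | step 8 | 2-(trimethylsilyl)ethyl (2R)-2-[(3S,6S)-6-(3-methoxy-3-oxopropyl)-6-methyl-1,2-dioxan-3-yl]propanoate | COC(=O)CC[C@]1(C)CC[C@@H]([C@@H](C)C(=O)OCC[Si](C)(C)C)OO1
F4 | step 4 | methyl (4R)-4-methyl-5-[(3-phenyl-2,3-dihydro-1,3-benzoxazol-2-yl)oxy]-4-[(triethylsilyl)peroxy]pentanoate | COC(=O)CC[C@](C)(COC1Oc2ccccc2N1c1ccccc1)OO[Si](CC)(CC)CC
F5 | step 3 | methyl (4R)-4-methyl-5-[(triethylsilyl)oxy]-4-[(triethylsilyl)peroxy]pentanoate | COC(=O)CC[C@](C)(CO[Si](CC)(CC)CC)OO[Si](CC)(CC)CC
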